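**Retrosynthetic overview**

- Target 16 is traced back to phenol 14 by hydrogenolysis of the ring B benzyl ester and O-methylation of the ring A 4-hydroxyl.
- The strategy rests on ring A, numbered C1 (carbonyl-bearing), C2 (propyl), C4 and C6 (oxygen). This pattern maps onto a hex-2-ynoate (C1, C2, propyl, carbonyl) plus 1,1-dimethoxy-3-(trimethylsilyloxy)buta-1,3-diene (C3–C6), with bonds C2–C3 and C1–C6 made in one Diels–Alder benzannulation.
- The depside C(=O)–O bond is therefore made on the unhindered hex-2-ynoic acid (compound 7), before the two ortho substituents of ring A exist.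
- Ynoate 7 comes from benzyl olivetolate 5, made from olivetol by formylation, oxidation and benzylation. Diene 11 comes from 1,1-dimethoxyethene and acetyl chloride.
- Ring B is bought as olivetol. Ring A is the only ring formed (step 7).

Key step: step 7

Remark on the chemistry: the target has no stereocentre, and salicylic acids of the ring B type decarboxylate on heating, so 4 and 16 are handled at or below room temperature.

**Route**

Step 1
Reactants: 1 olivetol (5-pentylresorcinol)
Product: 3 2,4-dihydroxy-6-pentylbenzaldehyde, via aryl iminium chloride 2 (not isolated)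
Conditions: POCl3, DMF, 0 °C to rt; then H2O, 50 °C
Reagents that add atoms: N,N-dimethylformamide (CN(C)C=O); water (O)
Why: Vilsmeier–Haack formylation, which for 5-alkylresorcinols attacks the ring carbon para to one hydroxyl and ortho to the other rather than the carbon between the two hydroxyls; the iminium salt is hydrolysed on aqueous work-up.

Step 2
Reactants: 3 2,4-dihydroxy-6-pentylbenzaldehyde
Product: 4 olivetolic acid (2,4-dihydroxy-6-pentylbenzoic acid)
Conditions: NaClO2, NaH2PO4, DMSO/H2O, 0 °C to rt
Reagents that add atoms: sodium chlorite ([Na+].[O-]Cl=O)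
Why: Lindgren–Pinnick oxidation, a method developed on hydroxybenzaldehydes; chlorous acid adds to the aldehyde and fragments to the acid, while DMSO reduces the hypochlorous acid formed before it can chlorinate the electron-rich ring.

Step 3
Reactants: 4 olivetolic acid
Product: 5 benzyl olivetolate (benzyl 2,4-dihydroxy-6-pentylbenzoate)
Conditions: BnBr, KHCO3, DMF, rt
Reagents that add atoms: benzyl bromide (BrCc1ccccc1)
Why: SN2 O-alkylation of the carboxylate; hydrogen carbonate ionises only the carboxylic acid, so neither phenol is benzylated.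

Step 4
Reactants: 5 benzyl olivetolate; 6 hex-2-ynoic acid
Product: 7 benzyl 4-(hex-2-ynoyloxy)-2-hydroxy-6-pentylbenzoate
Conditions: DCC, DMAP (5 mol%), CH2Cl2, 0 °C
Reagents that add atoms: none
Why: Steglich esterification, the routine way to aryl alk-2-ynoates; the 4-hydroxyl is free and the more nucleophilic one, whereas the 2-hydroxyl is hydrogen-bonded to the benzyl ester carbonyl, so one equivalent of acid acylates O4 only.

Step 5
Reactants: 8 1,1-dimethoxyethene (2.1 equiv); 9 acetyl chloride
Product: 10 4,4-dimethoxybut-3-en-2-one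
Conditions: Et2O, 0 °C to rt
Reagents that add atoms: none
Why: C-acylation of a ketene acetal by an acid chloride, giving the acylketene acetal after proton loss; the second equivalent of 8 takes up the HCl and collapses to methyl acetate and chloromethane.

Step 6
Reactants: 10 4,4-dimethoxybut-3-en-2-one
Product: 11 1,1-dimethoxy-3-(trimethylsilyloxy)buta-1,3-diene
Conditions: TMSCl, Et3N, ZnCl2 (cat.), toluene, 40 °C; filtration and distillation without aqueous work-up
Reagents that add atoms: chlorotrimethylsilane (C[Si](C)(C)Cl)
Why: Amine/ZnCl2 silyl enol ether formation at the methyl group, the only enolisable position of the push-pull enone, as used for other 2-silyloxydienes.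

Step 7
Reactants: 7 benzyl 4-(hex-2-ynoyloxy)-2-hydroxy-6-pentylbenzoate; 11 1,1-dimethoxy-3-(trimethylsilyloxy)buta-1,3-diene (3 equiv, added in portions)
Product: 14 benzyl 2-hydroxy-4-[(4-hydroxy-2-methoxy-6-propylbenzoyl)oxy]-6-pentylbenzoate, via cyclohexadiene cycloadduct 12 (not isolated), via aryl silyl ether 13 (not isolated)
Conditions: toluene, 120 °C, sealed tube; then 1 M HCl, THF, 0 °C to rt
Reagents that add atoms: none
Why: The electron-rich diene 11 and the electron-poor ynoate 7 combine in a thermal, concerted but asynchronous normal-demand Diels–Alder reaction, the known benzannulation of 1,1-dialkoxy-3-silyloxybutadienes with alk-2-ynoates to resorcylates. Ring A is closed by this intermolecular [4+2] cycloaddition (four diene carbons plus the two alkyne carbons), which forms C2–C3 and C1–C6 and gives cyclohexa-1,4-diene 12. Ionisation of one ketal methoxy group at C6, assisted by the adjacent silyl enol ether, and loss of a C3 proton expel methanol and aromatise 12 to aryl silyl ether 13, which dilute acid hydrolyses to phenol 14; no stereocentre is created. The step needs regioselectivity, and the substrate provides it: the diene CH2 terminus, which receives electron density from the silyloxy and from both methoxy groups, bonds to the propyl-bearing β-carbon where the ynoate LUMO is largest, so the ketene-acetal carbon ends up next to the ester carbonyl. The aryl ester lowers the alkyne LUMO more than an alkyl ester would, which offsets the retarding β-propyl group, and its carbonyl has no ortho neighbours at the time the depside C–O bond is made. The excess of 11 takes up the liberated methanol and any proton or silyl exchange at the chelated ring B hydroxyl, which the acidic work-up restores.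

Step 8
Reactants: 14 benzyl 2-hydroxy-4-[(4-hydroxy-2-methoxy-6-propylbenzoyl)oxy]-6-pentylbenzoate
Product: 15 benzyl 4-[(2,4-dimethoxy-6-propylbenzoyl)oxy]-2-hydroxy-6-pentylbenzoate
Conditions: MeI (1.2 equiv), K2CO3, acetone, rt
Reagents that add atoms: iodomethane (CI)
Why: Williamson ether synthesis; the ring A 4-hydroxyl is para to an ester carbonyl, acidic and unhindered, whereas the ring B 2-hydroxyl is held in a hydrogen bond to the benzyl ester and stays unalkylated under these mild conditions.

Step 9
Reactants: 15 benzyl 4-[(2,4-dimethoxy-6-propylbenzoyl)oxy]-2-hydroxy-6-pentylbenzoate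
Product: 16 4-[(2,4-dimethoxy-6-propylbenzoyl)oxy]-2-hydroxy-6-pentylbenzoic acid (target, CNP0324837.0)
Conditions: H2 (1 atm), Pd/C (10% Pd on carbon), EtOAc, rt
Reagents that add atoms: none
Why: Catalytic hydrogenolysis of the benzyl ester; the hindered aryl ester and the aryl methyl ethers are inert, and room temperature avoids decarboxylation of the salicylic acid.

**Compound list**

1 | olivetol (5-pentylresorcinol) | CCCCCc1cc(O)cc(O)c1 | starting material
2 | N-[(2,4-dihydroxy-6-pentylphenyl)methylidene]-N-methylmethanaminium chloride | CCCCCc1cc(O)cc(O)c1C=[N+](C)C.[Cl-] | intermediate (not isolated)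
3 | 2,4-dihydroxy-6-pentylbenzaldehyde | CCCCCc1cc(O)cc(O)c1C=O | intermediate
4 | olivetolic acid (2,4-dihydroxy-6-pentylbenzoic acid) | CCCCCc1cc(O)cc(O)c1C(=O)O | intermediate
5 | benzyl olivetolate (benzyl 2,4-dihydroxy-6-pentylbenzoate) | CCCCCc1cc(O)cc(O)c1C(=O)OCc1ccccc1 | intermediate
6 | hex-2-ynoic acid | CCCC#CC(=O)O | starting material
7 | benzyl 4-(hex-2-ynoyloxy)-2-hydroxy-6-pentylbenzoate | CCCC#CC(=O)Oc1cc(O)c(C(=O)OCc2ccccc2)c(CCCCC)c1 | intermediate
8 | 1,1-dimethoxyethene | C=C(OC)OC | starting material
9 | acetyl chloride | CC(Cl)=O | starting material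
10 | 4,4-dimethoxybut-3-en-2-one | CC(=O)C=C(OC)OC | intermediate
11 | 1,1-dimethoxy-3-(trimethylsilyloxy)buta-1,3-diene | C=C(O[Si](C)(C)C)C=C(OC)OC | intermediate
12 | benzyl 4-{[6,6-dimethoxy-2-propyl-4-(trimethylsilyloxy)cyclohexa-1,4-diene-1-carbonyl]oxy}-2-hydroxy-6-pentylbenzoate | CCCCCc1cc(OC(=O)C2=C(CCC)CC(O[Si](C)(C)C)=CC2(OC)OC)cc(O)c1C(=O)OCc1ccccc1 | intermediate (not isolated)
13 | benzyl 2-hydroxy-4-{[2-methoxy-6-propyl-4-(trimethylsilyloxy)benzoyl]oxy}-6-pentylbenzoate | CCCCCc1cc(OC(=O)c2c(CCC)cc(O[Si](C)(C)C)cc2OC)cc(O)c1C(=O)OCc1ccccc1 | intermediate (not isolated)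
14 | benzyl 2-hydroxy-4-[(4-hydroxy-2-methoxy-6-propylbenzoyl)oxy]-6-pentylbenzoate | CCCCCc1cc(OC(=O)c2c(CCC)cc(O)cc2OC)cc(O)c1C(=O)OCc1ccccc1 | intermediate
15 | benzyl 4-[(2,4-dimethoxy-6-propylbenzoyl)oxy]-2-hydroxy-6-pentylbenzoate | CCCCCc1cc(OC(=O)c2c(CCC)cc(OC)cc2OC)cc(O)c1C(=O)OCc1ccccc1 | intermediate
16 | 4-[(2,4-dimethoxy-6-propylbenzoyl)oxy]-2-hydroxy-6-pentylbenzoic acid | CCCCCc1cc(OC(=O)c2c(CCC)cc(OC)cc2OC)cc(O)c1C(=O)O | target

**Step count**

Total steps: 9. Longest linear sequence: 7 (steps 1, 2, 3, 4, 7, 8, 9); the diene branch (steps 5 and 6) joins at step 7.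

**Steps most likely to fail**

1. Step 7. The β-propyl ynoate may add too slowly, so that thermal decay of the diene and cleavage of the aryl ester by liberated methanol win over cycloaddition. The fallback builds ring A on a simple ester and joins the rings by classical depside coupling; it sets out from 11 and 5 and rejoins the route at 15.
   - Diene 11 would be heated neat at 130–140 °C with purchased methyl hex-2-ynoate (CCCC#CC(=O)OC), which carries no phenol and no transferable aryl ester.
   - The cycloadduct methyl 6,6-dimethoxy-2-propyl-4-(trimethylsilyloxy)cyclohexa-1,4-diene-1-carboxylate F1 would lose methanol to methyl 2-methoxy-6-propyl-4-(trimethylsilyloxy)benzoate F2, and dilute HCl would give methyl 4-hydroxy-2-methoxy-6-propylbenzoate F3.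
   - MeI and K2CO3 in acetone would give methyl 2,4-dimethoxy-6-propylbenzoate F4, and KOH in aqueous DMSO at 90 °C would hydrolyse the hindered ester to 2,4-dimethoxy-6-propylbenzoic acid F5.
   - Trifluoroacetic anhydride in toluene at rt would turn F5 into 2,4-dimethoxy-6-propylbenzoic trifluoroacetic anhydride F6, whose acylium-like carbonyl acylates the unchelated 4-hydroxyl of 5 despite the two ortho substituents and gives 15.

2. Step 2. Hypochlorous acid may chlorinate the free resorcinol ring, the strongly hydrogen-bonded, vinylogous-acid aldehyde may oxidise slowly, and the product may decarboxylate during isolation. The fallback oxidises with the phenols masked; it sets out from 3 and rejoins the route at 5.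
   - Aldehyde 3 would be converted with NaH and MOMCl in DMF into 2,4-bis(methoxymethoxy)-6-pentylbenzaldehyde F7.
   - Pinnick oxidation (NaClO2, NaH2PO4, 2-methylbut-2-ene, t-BuOH/H2O) would give 2,4-bis(methoxymethoxy)-6-pentylbenzoic acid F8.
   - BnBr and K2CO3 in DMF would give benzyl 2,4-bis(methoxymethoxy)-6-pentylbenzoate F9, and HCl in aqueous THF would remove both acetals to give 5.

3. Step 5. The ketene acetal may be lost to HCl-induced oligomerisation and over-acylation, and the oxocarbenium intermediate may be dealkylated to methyl acetoacetate. The fallback makes the enone from a dichlorovinyl ketone; it sets out from 9 and rejoins the route at 10.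
   - Acetyl chloride 9 would be added to 1,1-dichloroethene with AlCl3 in CH2Cl2 at 0 °C to give 4,4,4-trichlorobutan-2-one F10, which loses HCl on distillation to 4,4-dichlorobut-3-en-2-one F11.
   - NaOMe (2 equiv) in MeOH at 0 °C would replace both vinylic chlorides by addition–elimination, through 4-chloro-4-methoxybut-3-en-2-one F12, and deliver 10.

**Further compounds**

F1 | step 7 | methyl 6,6-dimethoxy-2-propyl-4-(trimethylsilyloxy)cyclohexa-1,4-diene-1-carboxylate | CCCC1=C(C(=O)OC)C(OC)(OC)C=C(O[Si](C)(C)C)C1
F2 | step 7 | methyl 2-methoxy-6-propyl-4-(trimethylsilyloxy)benzoate | CCCc1cc(O[Si](C)(C)C)cc(OC)c1C(=O)OC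
F3 | step 7 | methyl 4-hydroxy-2-methoxy-6-propylbenzoate | CCCc1cc(O)cc(OC)c1C(=O)OC
F4 | step 7 | methyl 2,4-dimethoxy-6-propylbenzoate | CCCc1cc(OC)cc(OC)c1C(=O)OC
F5 | step 7 | 2,4-dimethoxy-6-propylbenzoic acid | CCCc1cc(OC)cc(OC)c1C(=O)O
F6 | step 7 | 2,4-dimethoxy-6-propylbenzoic trifluoroacetic anhydride | CCCc1cc(OC)cc(OC)c1C(=O)OC(=O)C(F)(F)F
F7 | step 2 | 2,4-bis(methoxymethoxy)-6-pentylbenzaldehyde | CCCCCc1cc(OCOC)cc(OCOC)c1C=O
F8 | step 2 | 2,4-bis(methoxymethoxy)-6-pentylbenzoic acid | CCCCCc1cc(OCOC)cc(OCOC)c1C(=O)O
F9 | step 2 | benzyl 2,4-bis(methoxymethoxy)-6-pentylbenzoate | CCCCCc1cc(OCOC)cc(OCOC)c1C(=O)OCc1ccccc1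
F10 | step 5 | 4,4,4-trichlorobutan-2-one | CC(=O)CC(Cl)(Cl)Cl
F11 | step 5 | 4,4-dichlorobut-3-en-2-one | CC(=O)C=C(Cl)Cl
F12 | step 5 | 4-chloro-4-methoxybut-3-en-2-one | CC(=O)C=C(Cl)OC
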